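**Retrosynthetic overview**
1. Labels: Ca = CH carrying the 2-methylprop-1-enyl group; Cb = OCH at the ring fusion; Cc = CH at the ring fusion bonded to C3 of quinolone B. Ring A = pyran on quinolone A (C3, C4, O, Cb, Cc, Ca); ring B = gem-dimethylpyran on quinolone B (C3, C4, O, CMe2, Cb, Cc).
2. Feature: the chain CMe2–Cb(O)–Cc–C3–C2(=O), running through ring B into the pyridone of quinolone B, is a 2-hydroxyglutarate unit. C1–C5 and the (S) centre of L-glutamic acid map onto CMe2, Cb, Cc, C3 and C2.
3. Ring A (last): Ca–C3 by capture of an allyl cation from a tertiary allylic alcohol (made by cross-metathesis of a Cc vinyl group); Cb–O–C4 by SNAr on 4-chloro-1-methylquinolin-2-one.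
4. Ring B: O–CMe2 from the tertiary carbinol in acid. Pyridone of quinolone B: C3–C4 and N–C2 from the enolate of a trans-4-vinyl-5-(silyloxyisopropyl)butyrolactone and N-methylisatoic anhydride.
5. Forward order of rings: butyrolactone (from L-glutamic acid, vinyl set anti by cuprate addition) → pyridone of quinolone B → ring B → ring A.

Key step: step 7

Remark: closure of ring B in acid is assumed to end, under equilibrating conditions, at the 4-alkoxyquinolin-2-one (bond from O4), the pattern of the preferred 4-hydroxyquinolin-2-one tautomer; the competing closure through the lactam oxygen is treated under the risks.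

**Route**

Step 1
Reactants: 1 L-glutamic acid
Product: 2 (S)-5-oxotetrahydrofuran-2-carboxylic acid
Conditions: NaNO2, aq. HCl, 0 °C → rt
Reagents that add atoms: none
Why: Nitrous acid deamination–lactonisation runs with double inversion (α-lactone formed by the neighbouring carboxylate, opened by the γ-carboxylate), so the γ-lactone forms with net retention and the (S) centre that becomes Cb is carried over.

Step 2
Reactants: 2 (S)-5-oxotetrahydrofuran-2-carboxylic acid
Product: 5 (S)-5-(2-hydroxypropan-2-yl)dihydrofuran-2(3H)-one, via acid chloride 3 (not isolated), via methyl ketone 4 (not isolated)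
Conditions: (COCl)2, cat. DMF, CH2Cl2, 0 °C → rt, evaporate; MeMgBr (2.3 equiv), THF, −78 → −40 °C; aq. NH4Cl
Reagents that add atoms: methylmagnesium bromide, C[Mg]Br
Why: Acyl chloride formation and double Grignard addition: the acid chloride and the derived methyl ketone 4 are far more electrophilic than the γ-lactone, so at low temperature both methyl groups should add at the exocyclic carbonyl only, and the fast additions leave the adjacent stereocentre untouched.

Step 3
Reactants: 5 (S)-5-(2-hydroxypropan-2-yl)dihydrofuran-2(3H)-one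
Product: 6 (S)-5-[2-(triethylsilyloxy)propan-2-yl]dihydrofuran-2(3H)-one
Conditions: Et3SiOTf, 2,6-lutidine, CH2Cl2, 0 °C
Reagents that add atoms: triethylsilyl trifluoromethanesulfonate, CC[Si](CC)(CC)OS(=O)(=O)C(F)(F)F
Why: Silylation of the hindered tertiary alcohol with a silyl triflate and a non-nucleophilic base; the silyl ether masks the hydroxyl through the enolate, cuprate and amide-base steps and is removed by the acid of step 8.

Step 4
Reactants: 6 (S)-5-[2-(triethylsilyloxy)propan-2-yl]dihydrofuran-2(3H)-one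
Product: 7 (5S)-3-(phenylselanyl)-5-[2-(triethylsilyloxy)propan-2-yl]dihydrofuran-2(3H)-one (C3 epimers)
Conditions: LiN(iPr)2, THF, −78 °C; PhSeBr, −78 °C
Reagents that add atoms: benzeneselenenyl bromide, Br[Se]c1ccccc1
Why: α-Selenenylation of the lactone lithium enolate; the C3 configuration is of no consequence because that centre is removed in step 5.

Step 5
Reactants: 7 (5S)-3-(phenylselanyl)-5-[2-(triethylsilyloxy)propan-2-yl]dihydrofuran-2(3H)-one
Product: 9 (S)-5-[2-(triethylsilyloxy)propan-2-yl]furan-2(5H)-one, via selenoxide 8 (not isolated)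
Conditions: H2O2 (30 % aq.), pyridine, CH2Cl2, 0 °C → rt
Reagents that add atoms: none
Why: Oxidation to the selenoxide and syn elimination towards C4 (the only β-hydrogen) gives the butenolide under mild, near-neutral conditions that should not deprotonate the γ-position, so C5 stays (S).

Step 6
Reactants: 9 (S)-5-[2-(triethylsilyloxy)propan-2-yl]furan-2(5H)-one
Product: 10 (4R,5S)-4-ethenyl-5-[2-(triethylsilyloxy)propan-2-yl]dihydrofuran-2(3H)-one (trans)
Conditions: CH2=CHMgBr (3 equiv), CuBr·SMe2 (1.5 equiv), THF, −78 → −40 °C; aq. NH4Cl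
Reagents that add atoms: vinylmagnesium bromide, C=C[Mg]Br
Why: Conjugate addition of a vinyl cuprate to the butenolide takes place anti to the bulky C5 substituent, so the new centre (Cc) is set trans to it by substrate control, giving the (4R,5S) lactone.

Step 7
Reactants: 10 (4R,5S)-4-ethenyl-5-[2-(triethylsilyloxy)propan-2-yl]dihydrofuran-2(3H)-one; 11 N-methylisatoic anhydride
Product: 14 4-hydroxy-3-[(3S,4S)-4-hydroxy-5-methyl-5-(triethylsilyloxy)hex-1-en-3-yl]-1-methylquinolin-2(1H)-one, via N-carboxy adduct 12 (not isolated), via anilino ketolactone 13 (not isolated)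
Conditions: LiN(SiMe3)2 (2.2 equiv), THF, −78 °C; 11 (1.1 equiv), −78 °C → rt; AcOH (4 equiv), 50 °C
Reagents that add atoms: none
Why: The lithium enolate of 10 (lactone C3) is acylated at C4, the aroyl carbonyl of 11, which opens the anhydride to N-carboxylate 12, and the second equivalent of base takes the resulting 1,3-dicarbonyl compound out of further reaction as its enolate; on acidification the carbamic acid loses CO2 to give 13, whose N-methylamino nitrogen attacks the lactone carbonyl and expels the Cb oxygen, so that C3–C4 and N–C2 of quinolone B are formed and the product enolises to the aromatic 4-hydroxyquinolin-2-one. The closest known reaction type is the annulation of ester and lactone enolates with N-alkylisatoic anhydrides to 3-substituted 4-hydroxyquinolin-2-ones (crossed Claisen acylation followed by intramolecular aminolysis). The pyridone ring closes by a 6-exo-trig acyl substitution at the lactone carbonyl. No stereocentre is made: C3 of 12 and 13 is a labile 1,3-dicarbonyl position that ends sp2, and Cb and Cc lie outside the reacting atoms, so the (S) O–CH centre from glutamic acid and the anti vinyl centre are carried through unchanged. The step needs C-acylation at the aroyl and not the carbamate carbonyl, which the higher electrophilicity of C4 and the N-methyl group (no isocyanate pathway) secure, and a single acylation, which enolate formation of the product secures. Ring closure is left to the weakly acidic stage so that the Cb hydroxyl is released as the neutral alcohol and the neighbouring silyl ether is not disturbed.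

Step 8
Reactants: 14 4-hydroxy-3-[(3S,4S)-4-hydroxy-5-methyl-5-(triethylsilyloxy)hex-1-en-3-yl]-1-methylquinolin-2(1H)-one
Product: 16 (3S,4S)-4-ethenyl-3-hydroxy-2,2,6-trimethyl-2,3,4,6-tetrahydro-5H-pyrano[3,2-c]quinolin-5-one, via triol 15 (not isolated)
Conditions: TsOH·H2O (0.3 equiv), toluene, 80 °C
Reagents that add atoms: none
Why: Acid removes the silyl group and ionises the tertiary carbinol, and the enolic 4-oxygen captures the tertiary cation in a six-membered ring closure (dehydrative etherification, SN1); closure through the lactam oxygen would give an imidate-type tertiary ether that re-ionises under the conditions, so the 4-alkoxyquinolin-2-one should be the end point, and Cb and Cc are not involved.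

Step 9
Reactants: 16 (3S,4S)-4-ethenyl-3-hydroxy-2,2,6-trimethyl-2,3,4,6-tetrahydro-5H-pyrano[3,2-c]quinolin-5-one; 17 4-chloro-1-methylquinolin-2(1H)-one
Product: 18 (3S,4S)-4-ethenyl-2,2,6-trimethyl-3-[(1-methyl-2-oxo-1,2-dihydroquinolin-4-yl)oxy]-2,3,4,6-tetrahydro-5H-pyrano[3,2-c]quinolin-5-one
Conditions: NaH (1.3 equiv), THF/DMF, 0 °C; 17 (1.2 equiv), 0 → 50 °C
Reagents that add atoms: none
Why: Addition–elimination (SNAr) of the sodium alkoxide at C4 of the 4-chloroquinolin-2-one, a vinylogous carbamoyl chloride; the Cb–O bond is not broken, so the configuration is retained.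

Step 10
Reactants: 18 (3S,4S)-4-ethenyl-2,2,6-trimethyl-3-[(1-methyl-2-oxo-1,2-dihydroquinolin-4-yl)oxy]-2,3,4,6-tetrahydro-5H-pyrano[3,2-c]quinolin-5-one; 19 2-methylbut-3-en-2-ol
Product: 20 (3S,4S)-4-[(1E)-3-hydroxy-3-methylbut-1-en-1-yl]-2,2,6-trimethyl-3-[(1-methyl-2-oxo-1,2-dihydroquinolin-4-yl)oxy]-2,3,4,6-tetrahydro-5H-pyrano[3,2-c]quinolin-5-one
Conditions: second-generation Hoveyda–Grubbs catalyst (10 mol %), 19 (10 equiv), CH2Cl2, 40 °C
Reagents that add atoms: none
Why: Olefin cross-metathesis of the terminal vinyl group with an excess of the tertiary allylic alcohol, which homodimerises slowly, should give the (E)-disubstituted alkene; the quinolone double bonds are part of aromatic rings and do not take part.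

Step 11
Reactants: 20 (3S,4S)-4-[(1E)-3-hydroxy-3-methylbut-1-en-1-yl]-2,2,6-trimethyl-3-[(1-methyl-2-oxo-1,2-dihydroquinolin-4-yl)oxy]-2,3,4,6-tetrahydro-5H-pyrano[3,2-c]quinolin-5-one
Product: 21 the target CNP0107253.2
Conditions: TsOH·H2O (10 mol %), CH2Cl2/(CF3)2CHOH 4:1, 0 °C → rt
Reagents that add atoms: none
Why: Ionisation of the tertiary allylic alcohol gives a dimethylallyl-type cation that is attacked at its secondary terminus (Ca) by the nucleophilic C3 of the 4-alkoxyquinolin-2-one in an intramolecular Friedel–Crafts allylation (SN1′, 6-exo-trig); the Cb–O tether fixes the face of attack and the chair-like transition state places the dimethylvinyl arm on the convex face of the cis-fused bicycle, anti to the Cc–aryl bond and away from the ring-B CMe2 group, which should give (R)-Ca.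

**Compound list**
1 | L-glutamic acid | N[C@@H](CCC(=O)O)C(=O)O | starting material
2 | (S)-5-oxotetrahydrofuran-2-carboxylic acid | OC(=O)[C@@H]1CCC(=O)O1 | intermediate
3 | (S)-5-oxotetrahydrofuran-2-carbonyl chloride | ClC(=O)[C@@H]1CCC(=O)O1 | intermediate (not isolated)
4 | (S)-5-acetyldihydrofuran-2(3H)-one | CC(=O)[C@@H]1CCC(=O)O1 | intermediate (not isolated)
5 | (S)-5-(2-hydroxypropan-2-yl)dihydrofuran-2(3H)-one | CC(C)(O)[C@@H]1CCC(=O)O1 | intermediate
6 | (S)-5-[2-(triethylsilyloxy)propan-2-yl]dihydrofuran-2(3H)-one | CC[Si](CC)(CC)OC(C)(C)[C@@H]1CCC(=O)O1 | intermediate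
7 | (5S)-3-(phenylselanyl)-5-[2-(triethylsilyloxy)propan-2-yl]dihydrofuran-2(3H)-one, C3 epimers | CC[Si](CC)(CC)OC(C)(C)[C@@H]1CC([Se]c2ccccc2)C(=O)O1 | intermediate
8 | (5S)-3-(phenylseleninyl)-5-[2-(triethylsilyloxy)propan-2-yl]dihydrofuran-2(3H)-one | CC[Si](CC)(CC)OC(C)(C)[C@@H]1CC([Se](=O)c2ccccc2)C(=O)O1 | intermediate (not isolated)
9 | (S)-5-[2-(triethylsilyloxy)propan-2-yl]furan-2(5H)-one | CC[Si](CC)(CC)OC(C)(C)[C@@H]1C=CC(=O)O1 | intermediate
10 | (4R,5S)-4-ethenyl-5-[2-(triethylsilyloxy)propan-2-yl]dihydrofuran-2(3H)-one, trans | C=C[C@H]1CC(=O)O[C@@H]1C(C)(C)O[Si](CC)(CC)CC | intermediate (key-step precursor)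
11 | N-methylisatoic anhydride (1-methyl-2H-3,1-benzoxazine-2,4(1H)-dione) | CN1C(=O)OC(=O)c2ccccc12 | starting material
12 | {2-[(4S,5S)-4-ethenyl-2-oxo-5-(2-triethylsilyloxypropan-2-yl)tetrahydrofuran-3-carbonyl]phenyl}(methyl)carbamic acid, present as its lithium salt; C3 labile, C4 and C5 arranged as in 10 | O=C1O[C@H](C(C)(C)O[Si](CC)(CC)CC)[C@@H](C=C)C1C(=O)c1ccccc1N(C)C(=O)O | intermediate (not isolated)
13 | (4S,5S)-4-ethenyl-3-[2-(methylamino)benzoyl]-5-[2-(triethylsilyloxy)propan-2-yl]dihydrofuran-2(3H)-one; C3 labile, C4 and C5 arranged as in 10 | O=C1O[C@H](C(C)(C)O[Si](CC)(CC)CC)[C@@H](C=C)C1C(=O)c1ccccc1NC | intermediate (not isolated)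
14 | 4-hydroxy-3-[(3S,4S)-4-hydroxy-5-methyl-5-(triethylsilyloxy)hex-1-en-3-yl]-1-methylquinolin-2(1H)-one | C=C[C@@H](c1c(O)c2ccccc2n(C)c1=O)[C@H](O)C(C)(C)O[Si](CC)(CC)CC | intermediate (key-step product)
15 | 3-[(3S,4S)-4,5-dihydroxy-5-methylhex-1-en-3-yl]-4-hydroxy-1-methylquinolin-2(1H)-one | C=C[C@@H](c1c(O)c2ccccc2n(C)c1=O)[C@H](O)C(C)(C)O | intermediate (not isolated)
16 | (3S,4S)-4-ethenyl-3-hydroxy-2,2,6-trimethyl-2,3,4,6-tetrahydro-5H-pyrano[3,2-c]quinolin-5-one, 3-OH and 4-vinyl cis | C=C[C@H]1c2c(c3ccccc3n(C)c2=O)OC(C)(C)[C@H]1O | intermediate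
17 | 4-chloro-1-methylquinolin-2(1H)-one | Cn1c(=O)cc(Cl)c2ccccc12 | starting material
18 | (3S,4S)-4-ethenyl-2,2,6-trimethyl-3-[(1-methyl-2-oxo-1,2-dihydroquinolin-4-yl)oxy]-2,3,4,6-tetrahydro-5H-pyrano[3,2-c]quinolin-5-one | C=C[C@H]1c2c(c3ccccc3n(C)c2=O)OC(C)(C)[C@H]1Oc1cc(=O)n(C)c2ccccc12 | intermediate
19 | 2-methylbut-3-en-2-ol | CC(C)(O)C=C | starting material
20 | (3S,4S)-4-[(1E)-3-hydroxy-3-methylbut-1-en-1-yl]-2,2,6-trimethyl-3-[(1-methyl-2-oxo-1,2-dihydroquinolin-4-yl)oxy]-2,3,4,6-tetrahydro-5H-pyrano[3,2-c]quinolin-5-one | CC(C)(O)/C=C/[C@H]1c2c(c3ccccc3n(C)c2=O)OC(C)(C)[C@H]1Oc1cc(=O)n(C)c2ccccc12 | intermediate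
21 | CNP0107253.2: cis-fused bis(pyranoquinolinone) with Ca (R), Cb (S), Cc (S); 2-methylprop-1-enyl on Ca trans to the Cc–quinolone B bond | CC(C)=C[C@H]1c2c(c3ccccc3n(C)c2=O)O[C@H]2[C@@H]1c1c(c3ccccc3n(C)c1=O)OC2(C)C | target

**Totals**
Total step count: 11. Longest linear sequence: 11 steps (1 → 21); compounds 11, 17 and 19 are purchased.

**Three steps most likely to fail**

Step 8 (ring B). The tertiary cation may be captured by the lactam oxygen instead of O4 and not equilibrate, or a 1,2-hydride shift from Cb (pinacol-type) may outrun ring closure. The fallback sets out from 14 and comes back at 16. The enolic 4-hydroxyl of 14 is converted with PhNTf2 and Et3N in CH2Cl2 into 3-[(3S,4S)-4-hydroxy-5-methyl-5-(triethylsilyloxy)hex-1-en-3-yl]-1-methyl-2-oxo-1,2-dihydroquinolin-4-yl trifluoromethanesulfonate F1. KN(SiMe3)2 in THF (−78 → 0 °C) then deprotonates the Cb hydroxyl, the triethylsilyl group shifts from the tertiary to the secondary oxygen (1,2-silyl migration), and the tertiary alkoxide displaces the triflate at C4 in a six-membered addition–elimination. This should give (3S,4S)-4-ethenyl-2,2,6-trimethyl-3-(triethylsilyloxy)-2,3,4,6-tetrahydro-5H-pyrano[3,2-c]quinolin-5-one F2, and Bu4NF in THF frees the Cb hydroxyl to give 16. In this variant the ring oxygen is the carbinol oxygen and C4 carries the leaving group, so only the angular ring can form and no cation is involved.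

Step 11 (ring A). C3 of quinolone A may attack the wrong face of the allyl cation, or the cation may lose the Cc proton to a conjugated diene, which would erase Cc. The fallback sets out from 18 and comes back at 21.
- Cross-metathesis of 18 with but-3-en-2-one (second-generation Hoveyda–Grubbs catalyst, CH2Cl2, 40 °C) should give the (E)-enone (3S,4S)-2,2,6-trimethyl-3-[(1-methyl-2-oxo-1,2-dihydroquinolin-4-yl)oxy]-4-[(1E)-3-oxobut-1-en-1-yl]-2,3,4,6-tetrahydro-5H-pyrano[3,2-c]quinolin-5-one F3.
- Sc(OTf)3 in CH2Cl2 promotes intramolecular Friedel–Crafts conjugate addition of C3 of quinolone A to the enone (6-exo-trig). This step is reversible and should settle on the more stable Ca configuration, giving the analogue of 21 that carries a 2-oxopropyl group on Ca, F4.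
- MeMgBr with CeCl3 in THF at −78 °C converts the ketone into the analogue of 21 that carries a 2-hydroxy-2-methylpropyl group on Ca, F5.
- Acid-catalysed dehydration (TsOH·H2O, toluene, 60 °C) to the trisubstituted alkene gives 21.

Step 7 (key step). The enolate may be O-acylated or attack the carbamate carbonyl of 11, or decarboxylation and lactam formation may stall at open-chain material. The fallback sets out from 10 and comes back at 13. Commercial 2-[(tert-butoxycarbonyl)(methyl)amino]benzoic acid is activated with 1,1′-carbonyldiimidazole in THF to tert-butyl [2-(1H-imidazole-1-carbonyl)phenyl](methyl)carbamate F6. The lithium enolate of 10 (LiN(SiMe3)2, 2.2 equiv, THF, −78 °C) is C-acylated by it (Claisen acylation) to give tert-butyl {2-[(4S,5S)-4-ethenyl-2-oxo-5-(2-triethylsilyloxypropan-2-yl)tetrahydrofuran-3-carbonyl]phenyl}(methyl)carbamate F7. Me3SiOTf and 2,6-lutidine in CH2Cl2, then MeOH, remove the carbamate without touching the silyl ether and give 13, which closes to 14 on warming with AcOH as in step 7.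

**Further compounds**
F1 | step 8 | 3-[(3S,4S)-4-hydroxy-5-methyl-5-(triethylsilyloxy)hex-1-en-3-yl]-1-methyl-2-oxo-1,2-dihydroquinolin-4-yl trifluoromethanesulfonate | C=C[C@@H](c1c(OS(=O)(=O)C(F)(F)F)c2ccccc2n(C)c1=O)[C@H](O)C(C)(C)O[Si](CC)(CC)CC
F2 | step 8 | (3S,4S)-4-ethenyl-2,2,6-trimethyl-3-(triethylsilyloxy)-2,3,4,6-tetrahydro-5H-pyrano[3,2-c]quinolin-5-one | C=C[C@H]1c2c(c3ccccc3n(C)c2=O)OC(C)(C)[C@H]1O[Si](CC)(CC)CC
F3 | step 11 | (3S,4S)-2,2,6-trimethyl-3-[(1-methyl-2-oxo-1,2-dihydroquinolin-4-yl)oxy]-4-[(1E)-3-oxobut-1-en-1-yl]-2,3,4,6-tetrahydro-5H-pyrano[3,2-c]quinolin-5-one | CC(=O)/C=C/[C@H]1c2c(c3ccccc3n(C)c2=O)OC(C)(C)[C@H]1Oc1cc(=O)n(C)c2ccccc12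
F4 | step 11 | analogue of 21 with a 2-oxopropyl group on Ca (configuration at Ca, Cb, Cc as in 21) | CC(=O)C[C@H]1c2c(c3ccccc3n(C)c2=O)O[C@H]2[C@@H]1c1c(c3ccccc3n(C)c1=O)OC2(C)C
F5 | step 11 | analogue of 21 with a 2-hydroxy-2-methylpropyl group on Ca (configuration as in 21) | CC(C)(O)C[C@H]1c2c(c3ccccc3n(C)c2=O)O[C@H]2[C@@H]1c1c(c3ccccc3n(C)c1=O)OC2(C)C
F6 | step 7 | tert-butyl [2-(1H-imidazole-1-carbonyl)phenyl](methyl)carbamate | CN(C(=O)OC(C)(C)C)c1ccccc1C(=O)n1ccnc1
F7 | step 7 | tert-butyl {2-[(4S,5S)-4-ethenyl-2-oxo-5-(2-triethylsilyloxypropan-2-yl)tetrahydrofuran-3-carbonyl]phenyl}(methyl)carbamate, C3 labile | O=C1O[C@H](C(C)(C)O[Si](CC)(CC)CC)[C@@H](C=C)C1C(=O)c1ccccc1N(C)C(=O)OC(C)(C)C
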